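## Structural features

The target is a germacranolide. A ten-membered carbocycle (C1–C10) is fused trans at C7–C8 to an α-methylene-γ-butyrolactone (C11, C12, exocyclic C13, ring oxygen on C8); C14 is the methyl on C10 and C15 the methyl on C4. C4–C5 is a cis-epoxide (C3 and C6 on the same side of the oxirane, so it maps onto a Z olefin), C6 carries a 3-methylbut-2-enoate (senecioate), C9 a free secondary hydroxyl, and C1–C3 is a bare trimethylene run. Seven stereocentres are contiguous from C4 to C10 (4R,5S,6R,7S,8S,9R,10R). C8/C9/C10 form an anti,anti triad, and the epoxide oxygen stands threo to the C6 oxygen, on the olefin face away from C7. The fragile groups are the exocyclic enoate (Michael acceptor), the trisubstituted epoxide next to an ester (acid), the senecioate (deconjugation by strong base), and the lactone itself, which can migrate to a free C6 or C9 hydroxyl under base. The real difficulty is to close the strained ten-membered ring with the Z geometry intact, to place the epoxide on the correct face, and to tell the three oxygen functions on C6, C8 and C9 apart. The key step exploits the C3–C4 bond: it joins the unfunctionalised sp3 chain C1–C3 to the methyl-bearing sp2 carbon C4 of the Z olefin. Neither end is a stereocentre, so a primary alkylborane on C3 and a Z-vinyl iodide on C4 can close the ring with only a geometry to preserve.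

## Logic of the disconnections

32 back to 29 and 30. The O–Si bond at C9 is added and the ester C–O bond at C6 is cut. C6 and C9 are secondary carbinols of similar hindrance, so C9 stays masked (31) while C6 is acylated, and the senecioate is attached late because it would not survive enolate chemistry. The forward steps must avoid deconjugation of the acyl group, and the last desilylation must be non-basic, since the freed C9 hydroxyl could take over the lactone or add to C13.

29 back to 28. The two C–O bonds of the oxirane are cut, which removes C4 and C5 as stereocentres and returns the Z olefin. The forward step must attack the olefin face away from C7, which is the face of the C6 hydroxyl when H6 lies in the olefin plane, and must leave the two electron-poor olefins alone. A peracid is chosen over VO(acac)2 with t-BuOOH: the small O–C6–C5=C4 dihedral that a vanadate ester needs is reached in a medium ring from the conformer that leads to the other epoxide.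

28 back to 23 through 27 and 25. The O–Si bond at C6 is re-formed and the C11=C13 bond is removed. The methylene group comes from enolate chemistry, which requires both hydroxyls masked (a C6 alkoxide would translactonise) and neither epoxide nor senecioate present. This simplifies the lactone to its CH2 form. The forward demand is a triethylsilyl ether on C6 that is cleaved while the tert-butyldimethylsilyl ether on C9 stays.

23 back to 21. The C3–C4 bond is cut, opening the ring. 21 is an open chain that already holds C6–C10 and the Z geometry, so every stereocentre except the epoxide is set without a medium ring. Both 21 and 23 were compared with 32 centre by centre; constitution, configuration at C6–C10 and geometry (C3 cis to C6) agree, so they are used unchanged. The forward step needs hydroboration of the monosubstituted olefin only, ring closure faster than intermolecular coupling, and retention of the iodide geometry.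

21 back to 15 and 16 through 20, 19 and 18. C4–I is traced to C4–Si and then to the alkyne, and the C5–C6 bond is cut. An iodide cis to C6 on the methyl-bearing carbon is what anti addition of H–Si to a propargylic alcohol followed by retentive iododesilylation gives; aluminium hydride routes to the same pattern would reduce the lactone. The side arm is reduced to a formyl group on C7 and a three-carbon nucleophile. The forward demands are Felkin–Anh control at C6, silicon going to the carbon distal to the hydroxyl, and reaction at the alkyne and the vinylsilane in the presence of the terminal olefin.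

15 back to 10 through 14, 13 and 12. The C6 formyl group is masked as a cyclic acetal, the C2=C3 bond is cut (methylenation), and C2 is taken back through the alcohol to the vinyl group of 10. Crotylboration delivers a vinyl group where the key step needs an allyl group, so one carbon is added. During this homologation C6 must be neither an olefin nor a free aldehyde. The acetal has to survive six steps and then be hydrolysed without loss of the C9 silyl ether.

10 back to 6 and 7 through 9. The C9–C10 bond is cut (with the O–Si bond). The anti C9/C10 pair is the signature of an E-crotyl reagent adding to a C9 aldehyde through a closed transition state; this removes two stereocentres and four carbons. The pinacol reagent alone is only weakly face-selective with α-oxygenated aldehydes, so a chiral acid catalyst, matched with the substrate's own preference, is used to secure Re-face attack. 6 must not epimerise at C8 before it reacts.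

6 back to 1 and 3 through 5, 4 and 2. C9 is returned to the alcohol level, the C6–C7 bond is cut, and the silyl ether is removed. The butenolide β-carbon is the natural acceptor, and the C8 substituent sends the incoming group to the opposite face, which fixes the trans lactone. C6 is brought in as a dioxolanyl radical, already at the aldehyde level; a vinyl group at C7 could not be told apart from the C10 vinyl and allyl groups in the later hydroboration and in any oxidative cleavage. The forward demand is anti selectivity in the radical addition.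

## Other disconnections considered

Alternative 1: The cut is in the saturated run. An olefin is placed at C1=C2 (diene A1) and then opened to the two C–S bonds of the eleven-membered cyclic sulfone A2. In the forward direction A2 undergoes a Ramberg–Bäcklund reaction with in situ α-bromination (KOH on alumina, CBr2F2): the episulfone forms, SO2 is lost, and the ring contracts from eleven to ten atoms to give A1.
- In its favour: the ring is first closed one atom larger by C–S bond formation at two primary carbons, which is far less strained than a direct ten-ring C–C closure. The extrusion is irreversible, needs no transition metal, and A1 carries only robust groups (acetonide, PMB ether, TBDPS ether).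
- Against it here: the olefin it makes is one the target lacks, so C1=C2 must later be saturated beside C4=C5. The strongly basic medium with an electrophilic bromine source must spare the trisubstituted olefin. The lactone carbons arrive as a silyloxyethyl chain at the alcohol level, so oxidation, diol release, lactonisation onto O8 rather than O9, methylenation, epoxidation and acylation all remain.
- Comparison: both plans carry C6–C10 intact into the ring, and both need high dilution for the closing event and a preformed Z C4=C5 olefin; on these points they are equal. The alternative is the better plan on the ring-forming event itself, which is less demanding and needs neither a stereodefined vinyl iodide nor palladium. The chosen plan forms the ring in one event instead of two and is several steps shorter, because the lactone is present from the first step.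

Alternative 2: No ring bond is cut. The transannular bond C4–C9 is added, which turns the ten-membered ring into the cis-fused decalin mesylate A4 (tertiary C9 hydroxyl, angular methyl on C4, equatorial C5 mesylate anti-periplanar to C4–C9). In the forward direction the C9 alkoxide of A4 triggers a Wharton–Grob fragmentation: C4–C9 breaks, C4=C5 and the C9 carbonyl form, and the (Z)-cyclodecenone A3 is released.
- In its favour: there is no macrocyclisation and no dilution, the stereocentres C6–C8 can be set on a six-membered ring, and the olefin geometry follows stereospecifically from the anti-periplanar alignment.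
- Against it here: A4 has six contiguous stereocentres, two of them fully substituted ring-fusion carbons, and making it would dominate the route. In A3, C10 lies next to the new C9 ketone and can epimerise under the basic conditions. The ketone must then be reduced to the 9R alcohol on a flexible ten-membered ring. The C7 vinyl group needs oxidation and one more carbon to become the methylene lactone.
- Comparison: the two plans are equal in that the olefin geometry is transferred stereospecifically. The alternative is the better plan on reliability of ring formation, since a fragmentation cannot oligomerise. The chosen plan is better at C9 and C10, which it sets in an open chain where neither is ever α to a carbonyl, and it is clearly shorter.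

Alternative 3: The cut is at C1–C10. The retro-[3,3] shift re-forms C3–C8 and gives the cyclohexanol A6, whose C8 carbinol carries the (E)-propenyl group (C9=C10–C14) and whose C3 carries the vinyl group (C2=C1), with the epoxide already on C4–C5. In the forward direction the potassium alkoxide of A6 (KH, 18-crown-6) undergoes an anionic oxy-Cope rearrangement through a chair with both alkenyl groups equatorial. C1–C10 forms, C3–C8 breaks, C10 is set, and protonation of the C8 enolate gives the ketone A5.
- In its favour: the ring grows from six to ten without a macrocyclisation, C10 is set by the pericyclic transition state, the epoxide is installed on a six-membered ring, and the regiodefined C8/C9 enolate could be oxidised at C9 in the same flask.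
- Against it here: A5 has no oxygen on C9 and a ketone at C8, so two stereocentres remain to be set on the ten-membered ring. The E C2=C3 olefin must be saturated next to an allylic epoxide. A6 is a crowded cyclohexanol whose alkoxide is generated beside an epoxide-bearing carbon. The lactone must still be built from the PMB-protected hydroxyethyl chain.
- Comparison: the alternative is the better plan at the ring-forming step (no dilution, no metal) and equal in how securely C10 is set. The chosen plan is better in that every stereocentre except the epoxide exists before the ring does, with fewer redox operations after cyclisation. The overall step count is about equal, or slightly longer for the alternative.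

Key step: step 15

Remark: germacrane numbering (C1–C10 ring, C11–C13 lactone carbons, C14 on C10, C15 on C4) is used for all intermediates. TBS = tert-butyldimethylsilyl, TES = triethylsilyl, BDMS = benzyldimethylsilyl, 9-BBN = 9-borabicyclo[3.3.1]nonane. The C11 configuration of 25 and 26 does not matter, because C11 becomes sp2 in step 17.

Step 1
Reactants: 1 (S)-5-(hydroxymethyl)furan-2(5H)-one
Product: 2 (S)-5-[(TBS-oxy)methyl]furan-2(5H)-one
Conditions: TBSCl, imidazole, CH2Cl2, 0 °C → rt
Reagents that add atoms: tert-butyldimethylsilyl chloride, CC(C)(C)[Si](C)(C)Cl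
Why: Imidazole-promoted silylation of the primary alcohol; the bulky silyloxymethyl group on C8 later shields one face of the butenolide, and no stereocentre is touched.

Step 2
Reactants: 2 (S)-5-[(TBS-oxy)methyl]furan-2(5H)-one; 3 1,3-dioxolane
Product: 4 (4S,5S)-5-[(TBS-oxy)methyl]-4-(1,3-dioxolan-2-yl)dihydrofuran-2(3H)-one
Conditions: Ph2CO (0.3 equiv), 3 as solvent, hν (350 nm), degassed, rt
Reagents that add atoms: 1,3-dioxolane (3), C1COCO1
Why: Photochemical radical conjugate addition (Giese type), known for 5-substituted furanones: triplet benzophenone abstracts the C2 hydrogen of the dioxolane and the acetal radical adds to the butenolide β-carbon anti to the C8 substituent, which sets C7 and the trans lactone. C6 arrives at the aldehyde oxidation level as an acetal.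

Step 3
Reactants: 4 (4S,5S)-5-[(TBS-oxy)methyl]-4-(1,3-dioxolan-2-yl)dihydrofuran-2(3H)-one
Product: 5 (4S,5S)-4-(1,3-dioxolan-2-yl)-5-(hydroxymethyl)dihydrofuran-2(3H)-one
Conditions: HF·pyridine, pyridine, THF, 0 °C → rt
Reagents that add atoms: none
Why: Fluoride cleavage of the primary silyl ether under buffered, non-basic conditions, which leave the dioxolane and the lactone intact.

Step 4
Reactants: 5 (4S,5S)-4-(1,3-dioxolan-2-yl)-5-(hydroxymethyl)dihydrofuran-2(3H)-one
Product: 6 (2S,3S)-3-(1,3-dioxolan-2-yl)-5-oxotetrahydrofuran-2-carbaldehyde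
Conditions: Dess–Martin periodinane, CH2Cl2, 0 °C → rt; used crude
Reagents that add atoms: none
Why: Dess–Martin oxidation under neutral conditions gives the α-acyloxy aldehyde without enolisation at C8; the crude aldehyde is carried on at once.

Step 5
Reactants: 6 (2S,3S)-3-(1,3-dioxolan-2-yl)-5-oxotetrahydrofuran-2-carbaldehyde; 7 (E)-crotylboronic acid pinacol ester
Product: 9 (4S,5S)-4-(1,3-dioxolan-2-yl)-5-[(1R,2R)-1-hydroxy-2-methylbut-3-en-1-yl]dihydrofuran-2(3H)-one, via pinacol borate ester 8 (not isolated)
Conditions: 7 (1.5 equiv), (R)-3,3′-bis(2,4,6-triisopropylphenyl)-1,1′-binaphthyl-2,2′-diyl hydrogen phosphate (5 mol%), 4 Å MS, toluene, −30 °C; aq. NaHCO3 work-up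
Reagents that add atoms: (E)-crotylboronic acid pinacol ester (7), C/C=C/CB1OC(C)(C)C(C)(C)O1
Why: Chiral-phosphoric-acid-catalysed crotylboration through a closed chair (Zimmerman–Traxler) transition state: the E geometry of 7 gives the anti C9/C10 pair. Re-face attack (9R, anti to the C8 oxygen) is favoured by the catalyst, whose R enantiomer is expected to direct Re attack as with simple aldehydes, and by the polar Felkin–Anh preference of the α-oxygenated aldehyde, so the two act together. Borate 8 is hydrolysed at work-up.

Step 6
Reactants: 9 (4S,5S)-4-(1,3-dioxolan-2-yl)-5-[(1R,2R)-1-hydroxy-2-methylbut-3-en-1-yl]dihydrofuran-2(3H)-one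
Product: 10 (4S,5S)-5-[(1R,2R)-1-(TBS-oxy)-2-methylbut-3-en-1-yl]-4-(1,3-dioxolan-2-yl)dihydrofuran-2(3H)-one
Conditions: TBSOTf, 2,6-lutidine, CH2Cl2, −78 → −20 °C
Reagents that add atoms: tert-butyldimethylsilyl trifluoromethanesulfonate, CC(C)(C)[Si](C)(C)OS(=O)(=O)C(F)(F)F
Why: Silyl triflate silylation of the hindered secondary alcohol; at low temperature O-silylation is much faster than activation of the cyclic acetal by the bulky triflate.

Step 7
Reactants: 10 (4S,5S)-5-[(1R,2R)-1-(TBS-oxy)-2-methylbut-3-en-1-yl]-4-(1,3-dioxolan-2-yl)dihydrofuran-2(3H)-one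
Product: 12 (4S,5S)-5-[(1R,2R)-1-(TBS-oxy)-4-hydroxy-2-methylbutyl]-4-(1,3-dioxolan-2-yl)dihydrofuran-2(3H)-one, via B-alkyl-9-BBN adduct 11 (not isolated)
Conditions: 9-BBN (1.5 equiv), THF, 0 °C → rt; then NaBO3·4H2O, THF/H2O, rt
Reagents that add atoms: sodium perborate, [Na+].[Na+].O[B-]1(O)OO[B-](O)(O)OO1
Why: Anti-Markovnikov hydroboration of the only olefin in the molecule (lactone and acetal are inert to 9-BBN at rt), followed by perborate oxidation of the C–B bond. Perborate is mild enough to spare the lactone, which alkaline peroxide could open.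

Step 8
Reactants: 12 (4S,5S)-5-[(1R,2R)-1-(TBS-oxy)-4-hydroxy-2-methylbutyl]-4-(1,3-dioxolan-2-yl)dihydrofuran-2(3H)-one
Product: 13 (4S,5S)-5-[(1R,2R)-1-(TBS-oxy)-2-methyl-4-oxobutyl]-4-(1,3-dioxolan-2-yl)dihydrofuran-2(3H)-one
Conditions: Dess–Martin periodinane, CH2Cl2, rt
Reagents that add atoms: none
Why: Dess–Martin oxidation of the primary alcohol; the carbon α to the new aldehyde is a CH2 group, so C10 is not at risk.

Step 9
Reactants: 13 (4S,5S)-5-[(1R,2R)-1-(TBS-oxy)-2-methyl-4-oxobutyl]-4-(1,3-dioxolan-2-yl)dihydrofuran-2(3H)-one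
Product: 14 (4S,5S)-5-[(1R,2R)-1-(TBS-oxy)-2-methylpent-4-en-1-yl]-4-(1,3-dioxolan-2-yl)dihydrofuran-2(3H)-one
Conditions: Ph3PCH3Br, KN(SiMe3)2, THF, 0 °C; then 13, −78 → 0 °C
Reagents that add atoms: methyltriphenylphosphonium bromide, C[P+](c1ccccc1)(c1ccccc1)c1ccccc1.[Br-]
Why: Wittig methylenation; the non-stabilised ylide takes the aldehyde at low temperature much faster than the lactone carbonyl. This completes the one-carbon homologation of the vinyl group to the allyl terminus C1–C2=C3.

Step 10
Reactants: 14 (4S,5S)-5-[(1R,2R)-1-(TBS-oxy)-2-methylpent-4-en-1-yl]-4-(1,3-dioxolan-2-yl)dihydrofuran-2(3H)-one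
Product: 15 (2S,3S)-2-[(1R,2R)-1-(TBS-oxy)-2-methylpent-4-en-1-yl]-5-oxotetrahydrofuran-3-carbaldehyde
Conditions: pyridinium p-toluenesulfonate (0.3 equiv), acetone/H2O (9:1), 55 °C; used at once
Reagents that add atoms: water, O
Why: Acid-catalysed acetal hydrolysis through the oxocarbenium ion unveils the C6 formyl group; the weak pyridinium acid leaves the hindered secondary silyl ether in place, and the trans arrangement at C7 is the thermodynamic one.

Step 11
Reactants: 15 (2S,3S)-2-[(1R,2R)-1-(TBS-oxy)-2-methylpent-4-en-1-yl]-5-oxotetrahydrofuran-3-carbaldehyde; 16 1-propynylmagnesium bromide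
Product: 18 (4R,5S)-5-[(1R,2R)-1-(TBS-oxy)-2-methylpent-4-en-1-yl]-4-[(1R)-1-hydroxybut-2-yn-1-yl]dihydrofuran-2(3H)-one, via bromomagnesium alkoxide 17 (not isolated)
Conditions: 16 (1.5 equiv, 0.5 M in THF), THF, −78 °C; cold sat. aq. NH4Cl
Reagents that add atoms: 1-propynylmagnesium bromide (16), CC#C[Mg]Br
Why: Grignard 1,2-addition of the alkynyl nucleophile. In the Felkin–Anh arrangement the branched C8 substituent stands anti to the nucleophile, which passes the C7 hydrogen, and this should give the 6R carbinol. The low temperature and cold quench limit enolisation, β-elimination of the lactone oxygen and migration of the lactone to the new alkoxide.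

Step 12
Reactants: 18 (4R,5S)-5-[(1R,2R)-1-(TBS-oxy)-2-methylpent-4-en-1-yl]-4-[(1R)-1-hydroxybut-2-yn-1-yl]dihydrofuran-2(3H)-one
Product: 19 (4R,5S)-4-[(1R,2Z)-3-(BDMS)-1-hydroxybut-2-en-1-yl]-5-[(1R,2R)-1-(TBS-oxy)-2-methylpent-4-en-1-yl]dihydrofuran-2(3H)-one
Conditions: BnMe2SiH (1.2 equiv), [Cp*Ru(MeCN)3]PF6 (3 mol%), CH2Cl2, 0 °C → rt
Reagents that add atoms: benzyldimethylsilane, C[SiH](C)Cc1ccccc1
Why: Ruthenium-catalysed trans-hydrosilylation of the alkyne: H and Si add anti, and silicon goes to the methyl-bearing carbon distal to the free hydroxyl, so silicon ends up cis to C6. The catalyst does not hydrosilylate the terminal olefin or touch the lactone.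

Step 13
Reactants: 19 (4R,5S)-4-[(1R,2Z)-3-(BDMS)-1-hydroxybut-2-en-1-yl]-5-[(1R,2R)-1-(TBS-oxy)-2-methylpent-4-en-1-yl]dihydrofuran-2(3H)-one
Product: 20 (4R,5S)-5-[(1R,2R)-1-(TBS-oxy)-2-methylpent-4-en-1-yl]-4-[(1R,2Z)-1-hydroxy-3-iodobut-2-en-1-yl]dihydrofuran-2(3H)-one
Conditions: N-iodosuccinimide (1.2 equiv), (CF3)2CHOH, 0 °C, short reaction time
Reagents that add atoms: N-iodosuccinimide, O=C1CCC(=O)N1I
Why: Ipso iododesilylation (electrophilic substitution through the β-silyl cation) in hexafluoroisopropanol proceeds with retention of olefin geometry. The vinylsilane is far more nucleophilic than the unactivated monosubstituted olefin, so a small excess of reagent should react at silicon only.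

Step 14
Reactants: 20 (4R,5S)-5-[(1R,2R)-1-(TBS-oxy)-2-methylpent-4-en-1-yl]-4-[(1R,2Z)-1-hydroxy-3-iodobut-2-en-1-yl]dihydrofuran-2(3H)-one
Product: 21 (4S,5S)-5-[(1R,2R)-1-(TBS-oxy)-2-methylpent-4-en-1-yl]-4-[(1R,2Z)-3-iodo-1-(TES-oxy)but-2-en-1-yl]dihydrofuran-2(3H)-one
Conditions: TESCl, imidazole, CH2Cl2, 0 °C
Reagents that add atoms: chlorotriethylsilane, CC[Si](Cl)(CC)CC
Why: Mild silylation of the allylic alcohol gives the cyclisation precursor, with a C6 ether that is more labile than the C9 ether; imidazole is too weak a base to move the lactone.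

Step 15
Reactants: 21 (4S,5S)-5-[(1R,2R)-1-(TBS-oxy)-2-methylpent-4-en-1-yl]-4-[(1R,2Z)-3-iodo-1-(TES-oxy)but-2-en-1-yl]dihydrofuran-2(3H)-one
Product: 23 (4Z,6S,7S,8S,9R,10R)-9-(TBS-oxy)-6-(TES-oxy)germacr-4-en-12,8-olide, via B-alkyl-9-BBN adduct 22 (not isolated)
Conditions: 9-BBN (2 equiv), THF, rt; H2O; then slow addition (syringe pump) to Pd(dppf)Cl2 (20 mol%), AsPh3 (40 mol%), Cs2CO3 (3 equiv), DMF/THF/H2O, 50 °C, final concentration 2 mM
Reagents that add atoms: none
Why: 9-BBN adds anti-Markovnikov to the monosubstituted C2=C3 olefin (boron on C3) much faster than to the trisubstituted iodoalkene and does not reduce the lactone at rt, giving 22. Zerovalent palladium then inserts into the C4–I bond with retention, the base-activated borate transfers its primary alkyl group, and reductive elimination forms C3–C4. The closest known reaction type is the B-alkyl Suzuki–Miyaura macrocyclisation of ω-borylalkyl vinyl iodides. The ten-membered ring closes at the metal: intramolecular transmetalation gives an eleven-membered palladacycle that contracts to the carbocycle on reductive elimination, so no strained ten-membered transition state of the displacement or carbonyl-addition kind is needed. No stereocentre is formed; the only stereochemical element, the Z geometry at C4=C5, is carried over from the iodide. The step needs ring closure to outrun intermolecular coupling, which slow addition at high dilution and the turn imposed by the trans lactone and the Z olefin should secure. The wide bite angle of dppf, with AsPh3, favours reductive elimination over β-hydride elimination, and the carbonate base spares the lactone and both silyl ethers.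

Step 16
Reactants: 23 (4Z,6S,7S,8S,9R,10R)-9-(TBS-oxy)-6-(TES-oxy)germacr-4-en-12,8-olide
Product: 25 (4Z,6S,7S,8S,9R,10R,11R)-9-(TBS-oxy)-13-(dimethylamino)-6-(TES-oxy)germacr-4-en-12,8-olide, via lithium enolate 24 (not isolated)
Conditions: LiN(iPr)2 (1.3 equiv), THF, −78 °C; then CH2=NMe2+ I− (3 equiv), −78 °C → rt
Reagents that add atoms: dimethylmethylideneammonium iodide, C=[N+](C)C.[I-]
Why: Mannich reaction of the lithium lactone enolate with the preformed iminium salt; the electrophile should enter anti to the C7 substituent. The enolate has no β-leaving group, and both hydroxyls are masked, so the lactone cannot migrate.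

Step 17
Reactants: 25 (4Z,6S,7S,8S,9R,10R,11R)-9-(TBS-oxy)-13-(dimethylamino)-6-(TES-oxy)germacr-4-en-12,8-olide
Product: 27 (4Z,6S,7S,8S,9R,10R)-9-(TBS-oxy)-6-(TES-oxy)germacra-4,11(13)-dien-12,8-olide, via trimethylammonium iodide 26 (not isolated)
Conditions: MeI (excess), THF, rt; then sat. aq. NaHCO3, CH2Cl2, rt
Reagents that add atoms: none
Why: N-Methylation followed by E1cB elimination of trimethylamine (Hofmann-type) gives the exocyclic methylene lactone under bicarbonate, which is too mild to harm the silyl ethers.

Step 18
Reactants: 27 (4Z,6S,7S,8S,9R,10R)-9-(TBS-oxy)-6-(TES-oxy)germacra-4,11(13)-dien-12,8-olide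
Product: 28 (4Z,6S,7R,8S,9R,10R)-9-(TBS-oxy)-6-hydroxygermacra-4,11(13)-dien-12,8-olide
Conditions: pyridinium p-toluenesulfonate (0.2 equiv), MeOH/CH2Cl2 (1:4), 0 °C
Reagents that add atoms: none
Why: Acid-catalysed methanolysis removes the triethylsilyl ether much faster than the hindered tert-butyldimethylsilyl ether; under weak acid methanol does not add to the methylene lactone and the lactone does not migrate.

Step 19
Reactants: 28 (4Z,6S,7R,8S,9R,10R)-9-(TBS-oxy)-6-hydroxygermacra-4,11(13)-dien-12,8-olide
Product: 29 (4R,5S,6R,7R,8S,9R,10R)-9-(TBS-oxy)-4,5-epoxy-6-hydroxygermacr-11(13)-en-12,8-olide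
Conditions: m-CPBA (1.2 equiv), NaHCO3, CH2Cl2, 0 °C
Reagents that add atoms: 3-chloroperbenzoic acid, OOC(=O)c1cccc(Cl)c1
Why: Hydroxyl-directed peracid epoxidation (Henbest type). Allylic 1,3-strain with C3 keeps H6 in the olefin plane, so the C6 hydroxyl lies on the outer face away from C7; hydrogen-bonded delivery and peripheral attack both lead to that face and should give the threo (4R,5S) cis-epoxide. The methylene lactone is electron-poor and is not attacked.

Step 20
Reactants: 29 (4R,5S,6R,7R,8S,9R,10R)-9-(TBS-oxy)-4,5-epoxy-6-hydroxygermacr-11(13)-en-12,8-olide; 30 3-methylbut-2-enoyl chloride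
Product: 31 (4R,5S,6R,7R,8S,9R,10R)-9-(TBS-oxy)-4,5-epoxy-6-(3-methylbut-2-enoyloxy)germacr-11(13)-en-12,8-olide
Conditions: 30 (3 equiv), pyridine, 4-(dimethylamino)pyridine (0.2 equiv), CH2Cl2, 0 °C → rt
Reagents that add atoms: 3-methylbut-2-enoyl chloride (30), CC(C)=CC(=O)Cl
Why: Nucleophile-catalysed acylation of the only free hydroxyl; pyridine is a weak base, which keeps vinylketene formation and deconjugation of the acyl group low and does not promote lactone migration.

Step 21
Reactants: 31 (4R,5S,6R,7R,8S,9R,10R)-9-(TBS-oxy)-4,5-epoxy-6-(3-methylbut-2-enoyloxy)germacr-11(13)-en-12,8-olide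
Product: 32 (4R,5S,6R,7S,8S,9R,10R)-4,5-epoxy-9-hydroxy-6-(3-methylbut-2-enoyloxy)germacr-11(13)-en-12,8-olide
Conditions: HF·pyridine, pyridine, THF, 0 °C → rt
Reagents that add atoms: none
Why: Buffered fluoride cleavage of the last silyl ether; the medium is never basic, so the freed C9 hydroxyl neither takes over the lactone nor adds to C13, and the pyridine buffer protects the epoxide.

Compound list

1 | (S)-5-(hydroxymethyl)furan-2(5H)-one | O=C1C=C[C@@H](CO)O1 | starting material
2 | (S)-5-[(TBS-oxy)methyl]furan-2(5H)-one | O=C1C=C[C@@H](CO[Si](C)(C)C(C)(C)C)O1 | intermediate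
3 | 1,3-dioxolane | C1COCO1 | starting material
4 | (4S,5S)-5-[(TBS-oxy)methyl]-4-(1,3-dioxolan-2-yl)dihydrofuran-2(3H)-one (trans) | CC(C)(C)[Si](C)(C)OC[C@H]1OC(=O)C[C@@H]1C1OCCO1 | intermediate
5 | (4S,5S)-4-(1,3-dioxolan-2-yl)-5-(hydroxymethyl)dihydrofuran-2(3H)-one | OC[C@H]1OC(=O)C[C@@H]1C1OCCO1 | intermediate
6 | (2S,3S)-3-(1,3-dioxolan-2-yl)-5-oxotetrahydrofuran-2-carbaldehyde | O=C[C@H]1OC(=O)C[C@@H]1C1OCCO1 | intermediate
7 | (E)-crotylboronic acid pinacol ester | C/C=C/CB1OC(C)(C)C(C)(C)O1 | starting material
8 | pinacol borate ester of 9 (boron on the C9 oxygen; not isolated) | C=C[C@@H](C)[C@@H](OB1OC(C)(C)C(C)(C)O1)[C@H]1OC(=O)C[C@@H]1C1OCCO1 | intermediate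
9 | (4S,5S)-4-(1,3-dioxolan-2-yl)-5-[(1R,2R)-1-hydroxy-2-methylbut-3-en-1-yl]dihydrofuran-2(3H)-one | C=C[C@@H](C)[C@@H](O)[C@H]1OC(=O)C[C@@H]1C1OCCO1 | intermediate
10 | (4S,5S)-5-[(1R,2R)-1-(TBS-oxy)-2-methylbut-3-en-1-yl]-4-(1,3-dioxolan-2-yl)dihydrofuran-2(3H)-one | C=C[C@@H](C)[C@@H](O[Si](C)(C)C(C)(C)C)[C@H]1OC(=O)C[C@@H]1C1OCCO1 | intermediate
11 | B-alkyl-9-BBN adduct of 10 (boron on the terminal carbon; not isolated) | C1CCC2CCCC1B2CC[C@@H](C)[C@@H](O[Si](C)(C)C(C)(C)C)[C@H]1OC(=O)C[C@@H]1C1OCCO1 | intermediate
12 | (4S,5S)-5-[(1R,2R)-1-(TBS-oxy)-4-hydroxy-2-methylbutyl]-4-(1,3-dioxolan-2-yl)dihydrofuran-2(3H)-one | OCC[C@@H](C)[C@@H](O[Si](C)(C)C(C)(C)C)[C@H]1OC(=O)C[C@@H]1C1OCCO1 | intermediate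
13 | (4S,5S)-5-[(1R,2R)-1-(TBS-oxy)-2-methyl-4-oxobutyl]-4-(1,3-dioxolan-2-yl)dihydrofuran-2(3H)-one | O=CC[C@@H](C)[C@@H](O[Si](C)(C)C(C)(C)C)[C@H]1OC(=O)C[C@@H]1C1OCCO1 | intermediate
14 | (4S,5S)-5-[(1R,2R)-1-(TBS-oxy)-2-methylpent-4-en-1-yl]-4-(1,3-dioxolan-2-yl)dihydrofuran-2(3H)-one | C=CC[C@@H](C)[C@@H](O[Si](C)(C)C(C)(C)C)[C@H]1OC(=O)C[C@@H]1C1OCCO1 | intermediate
15 | (2S,3S)-2-[(1R,2R)-1-(TBS-oxy)-2-methylpent-4-en-1-yl]-5-oxotetrahydrofuran-3-carbaldehyde | C=CC[C@@H](C)[C@@H](O[Si](C)(C)C(C)(C)C)[C@H]1OC(=O)C[C@@H]1C=O | intermediate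
16 | 1-propynylmagnesium bromide | CC#C[Mg]Br | starting material
17 | bromomagnesium alkoxide of 18 (not isolated) | C=CC[C@@H](C)[C@@H](O[Si](C)(C)C(C)(C)C)[C@H]1OC(=O)C[C@@H]1[C@@H](O[Mg]Br)C#CC | intermediate
18 | (4R,5S)-5-[(1R,2R)-1-(TBS-oxy)-2-methylpent-4-en-1-yl]-4-[(1R)-1-hydroxybut-2-yn-1-yl]dihydrofuran-2(3H)-one | C=CC[C@@H](C)[C@@H](O[Si](C)(C)C(C)(C)C)[C@H]1OC(=O)C[C@@H]1[C@@H](O)C#CC | intermediate
19 | (4R,5S)-4-[(1R,2Z)-3-(BDMS)-1-hydroxybut-2-en-1-yl]-5-[(1R,2R)-1-(TBS-oxy)-2-methylpent-4-en-1-yl]dihydrofuran-2(3H)-one | C=CC[C@@H](C)[C@@H](O[Si](C)(C)C(C)(C)C)[C@H]1OC(=O)C[C@@H]1[C@@H](O)/C=C(/C)[Si](C)(C)Cc1ccccc1 | intermediate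
20 | (4R,5S)-5-[(1R,2R)-1-(TBS-oxy)-2-methylpent-4-en-1-yl]-4-[(1R,2Z)-1-hydroxy-3-iodobut-2-en-1-yl]dihydrofuran-2(3H)-one | C=CC[C@@H](C)[C@@H](O[Si](C)(C)C(C)(C)C)[C@H]1OC(=O)C[C@@H]1[C@@H](O)/C=C(/C)I | intermediate
21 | (4S,5S)-5-[(1R,2R)-1-(TBS-oxy)-2-methylpent-4-en-1-yl]-4-[(1R,2Z)-3-iodo-1-(TES-oxy)but-2-en-1-yl]dihydrofuran-2(3H)-one | C=CC[C@@H](C)[C@@H](O[Si](C)(C)C(C)(C)C)[C@H]1OC(=O)C[C@@H]1[C@@H](O[Si](CC)(CC)CC)/C=C(/C)I | intermediate
22 | B-alkyl-9-BBN adduct of 21 (boron on C3; not isolated) | C1CCC2CCCC1B2CCC[C@@H](C)[C@@H](O[Si](C)(C)C(C)(C)C)[C@H]1OC(=O)C[C@@H]1[C@@H](O[Si](CC)(CC)CC)/C=C(/C)I | intermediate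
23 | (4Z,6S,7S,8S,9R,10R)-9-(TBS-oxy)-6-(TES-oxy)germacr-4-en-12,8-olide | C1C(=O)O[C@@H]2[C@H](O[Si](C)(C)C(C)(C)C)[C@H](C)CCC/C(C)=C\[C@H](O[Si](CC)(CC)CC)[C@@H]12 | intermediate
24 | lithium enolate of 23 (C11=C12–OLi; not isolated) | C1=C(O[Li])O[C@@H]2[C@H](O[Si](C)(C)C(C)(C)C)[C@H](C)CCC/C(C)=C\[C@H](O[Si](CC)(CC)CC)[C@@H]12 | intermediate
25 | (4Z,6S,7S,8S,9R,10R,11R)-9-(TBS-oxy)-13-(dimethylamino)-6-(TES-oxy)germacr-4-en-12,8-olide | CN(C)C[C@@H]1C(=O)O[C@@H]2[C@H](O[Si](C)(C)C(C)(C)C)[C@H](C)CCC/C(C)=C\[C@H](O[Si](CC)(CC)CC)[C@@H]12 | intermediate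
26 | N-methyl quaternary ammonium iodide of 25 (not isolated) | C[N+](C)(C)C[C@@H]1C(=O)O[C@@H]2[C@H](O[Si](C)(C)C(C)(C)C)[C@H](C)CCC/C(C)=C\[C@H](O[Si](CC)(CC)CC)[C@@H]12.[I-] | intermediate
27 | (4Z,6S,7S,8S,9R,10R)-9-(TBS-oxy)-6-(TES-oxy)germacra-4,11(13)-dien-12,8-olide | C=C1C(=O)O[C@@H]2[C@H](O[Si](C)(C)C(C)(C)C)[C@H](C)CCC/C(C)=C\[C@H](O[Si](CC)(CC)CC)[C@@H]12 | intermediate
28 | (4Z,6S,7R,8S,9R,10R)-9-(TBS-oxy)-6-hydroxygermacra-4,11(13)-dien-12,8-olide | C=C1C(=O)O[C@@H]2[C@H](O[Si](C)(C)C(C)(C)C)[C@H](C)CCC/C(C)=C\[C@H](O)[C@@H]12 | intermediate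
29 | (4R,5S,6R,7R,8S,9R,10R)-9-(TBS-oxy)-4,5-epoxy-6-hydroxygermacr-11(13)-en-12,8-olide | C=C1C(=O)O[C@@H]2[C@H](O[Si](C)(C)C(C)(C)C)[C@H](C)CCC[C@@]3(C)O[C@H]3[C@H](O)[C@@H]12 | intermediate
30 | 3-methylbut-2-enoyl chloride | CC(C)=CC(=O)Cl | starting material
31 | (4R,5S,6R,7R,8S,9R,10R)-9-(TBS-oxy)-4,5-epoxy-6-(3-methylbut-2-enoyloxy)germacr-11(13)-en-12,8-olide | C=C1C(=O)O[C@@H]2[C@H](O[Si](C)(C)C(C)(C)C)[C@H](C)CCC[C@@]3(C)O[C@H]3[C@H](OC(=O)C=C(C)C)[C@@H]12 | intermediate
32 | (4R,5S,6R,7S,8S,9R,10R)-4,5-epoxy-9-hydroxy-6-(3-methylbut-2-enoyloxy)germacr-11(13)-en-12,8-olide | C=C1C(=O)O[C@@H]2[C@H](O)[C@H](C)CCC[C@@]3(C)O[C@H]3[C@H](OC(=O)C=C(C)C)[C@@H]12 | target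

Total step count: 21. Longest linear sequence: 21 steps (1 to 32); 3, 7, 16 and 30 are commercial and enter directly.

Least certain steps

Step 15 (key step). Ring closure may lose to intermolecular coupling (oligomerisation). Transmetalation into a strained ring may be slow enough that protodeboronation or β-hydride elimination of the alkylpalladium species takes over. Aqueous carbonate may also open the lactone. Fallback, from 21: Stille coupling with tributyl(vinyl)stannane (Pd(PPh3)4, CuI, DMF) puts a vinyl group on C4 and should give the C4-vinyl triene F1. Ring-closing metathesis between this vinyl group and the allyl terminus (second-generation Hoveyda–Grubbs catalyst, toluene, high dilution, 80 °C) closes C2=C3 and should give the cyclic 2,4-diene F2. Diimide (2-nitrobenzenesulfonyl hydrazide, Et3N), which prefers the disubstituted C2=C3 bond over the trisubstituted one, returns the route to 23.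

Step 5. Facial selectivity at the C9 aldehyde may be poor if catalyst control and substrate bias do not reinforce each other on this α-oxygenated substrate, or if C8 epimerises before addition. Fallback, from 6: addition of the chiral allenylzinc reagent generated from (S)-but-3-yn-2-yl methanesulfonate (Pd(OAc)2, PPh3, Et2Zn, THF, −20 °C). Anti SN2′ palladation and cyclic SE2′ addition fix the methyl centre by reagent control and should give the anti homopropargylic alcohol F3. Semihydrogenation (Pd/CaCO3 poisoned with Pb(OAc)2, quinoline, H2) then gives 9.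

Step 11. Facial selectivity at C6 may be modest with a small alkynyl nucleophile. The basic reagent may enolise the aldehyde and expel the lactone oxygen from C8, and the magnesium alkoxide may attack the lactone carbonyl. Fallback, from 18 obtained as a C6 epimer mixture: Dess–Martin oxidation to the ynone F4, then Corey–Bakshi–Shibata reduction with (R)-1-methyl-3,3-diphenyltetrahydro-1H,3H-pyrrolo[1,2-c][1,3,2]oxazaborole and catecholborane at −78 °C. The propynyl group is expected to act as the small substituent; the catalyst enantiomer would be confirmed on a model. This returns the route to 18 under neutral conditions.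

Step 19. Face selectivity may erode if a ring conformer places the C6 hydroxyl inside the olefin plane, and the chlorobenzoic acid formed may open the epoxy alcohol. Fallback, from 27 (before removal of the C6 silyl group): epoxidation with dimethyldioxirane (acetone, 0 °C), in which the bulky silyloxy group must sit outside and attack is purely peripheral and acid-free, should give the epoxy silyl ether F5. Pyridinium p-toluenesulfonate in MeOH then gives 29.

Step 21. Hydrogen fluoride may open the epoxide, or a slow reaction may force conditions under which the freed C9 hydroxyl attacks the lactone or C13. Fallback, from 28: acylate C6 first (30, pyridine, 4-(dimethylamino)pyridine) to the olefinic senecioate F6. Remove the C9 silyl group with HF·pyridine while no epoxide is present, giving the hydroxy diene F7. Epoxidise last with m-CPBA and NaHCO3 at 0 °C, relying on peripheral attack at the only electron-rich olefin, to reach 32.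

Further compounds

F1 | step 15 | C4-vinyl analogue of 21 (iodine replaced by vinyl, geometry retained) | C=CC[C@@H](C)[C@@H](O[Si](C)(C)C(C)(C)C)[C@H]1OC(=O)C[C@@H]1[C@@H](O[Si](CC)(CC)CC)/C=C(/C)C=C
F2 | step 15 | 2,3-didehydro analogue of 23 (ring 2,4-diene, C2=C3 drawn Z) | C1C(=O)O[C@@H]2[C@H](O[Si](C)(C)C(C)(C)C)[C@H](C)C/C=C\C(C)=C/[C@H](O[Si](CC)(CC)CC)[C@@H]12
F3 | step 5 | alkyne analogue of 9 (but-3-yn-1-yl in place of but-3-en-1-yl, anti) | C#C[C@@H](C)[C@@H](O)[C@H]1OC(=O)C[C@@H]1C1OCCO1
F4 | step 11 | C6 ketone (ynone) corresponding to 18 | C=CC[C@@H](C)[C@@H](O[Si](C)(C)C(C)(C)C)[C@H]1OC(=O)C[C@@H]1C(=O)C#CC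
F5 | step 19 | C6 triethylsilyl ether of 29 | C=C1C(=O)O[C@@H]2[C@H](O[Si](C)(C)C(C)(C)C)[C@H](C)CCC[C@@]3(C)O[C@H]3[C@H](O[Si](CC)(CC)CC)[C@@H]12
F6 | step 21 | C6 senecioate of 28 (C4=C5 olefin, C9 silyl ether) | C=C1C(=O)O[C@@H]2[C@H](O[Si](C)(C)C(C)(C)C)[C@H](C)CCC/C(C)=C\[C@H](OC(=O)C=C(C)C)[C@@H]12
F7 | step 21 | 4,5-deoxy analogue of 32 (C4=C5 Z olefin, free C9 hydroxyl) | C=C1C(=O)O[C@@H]2[C@H](O)[C@H](C)CCC/C(C)=C\[C@H](OC(=O)C=C(C)C)[C@@H]12
A1 | alternative 1 | acetonide-protected (1Z,4Z)-cyclodeca-1,4-diene with C6 PMB ether and C7 2-(TBDPS-oxy)ethyl chain | [C@@H]1(CCO[Si](c3ccccc3)(c3ccccc3)C(C)(C)C)[C@@H](OCc3ccc(OC)cc3)/C=C(C)\C/C=C\[C@@H](C)[C@H]2OC(C)(C)O[C@@H]12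
A2 | alternative 1 | eleven-membered cyclic sulfone bridging C1 and C2 (precursor of A1) | [C@@H]1(CCO[Si](c3ccccc3)(c3ccccc3)C(C)(C)C)[C@@H](OCc3ccc(OC)cc3)/C=C(C)\CCS(=O)(=O)C[C@@H](C)[C@H]2OC(C)(C)O[C@@H]12
A3 | alternative 2 | (Z)-cyclodec-5-enone with C6 TES ether, C7 vinyl, C8 PMB ether, C10 methyl | O=C1[C@H](C)CCC/C(C)=C\[C@H](O[Si](CC)(CC)CC)[C@@H](C=C)[C@@H]1OCc2ccc(OC)cc2
A4 | alternative 2 | cis-fused decalin with tertiary C9 hydroxyl, angular C4 methyl and equatorial C5 mesylate (precursor of A3) | O[C@@]12[C@H](C)CCC[C@@]2(C)[C@@H](OS(C)(=O)=O)[C@H](O[Si](CC)(CC)CC)[C@@H](C=C)[C@@H]1OCc3ccc(OC)cc3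
A5 | alternative 3 | ten-membered C8 ketone with (E)-C2=C3 olefin, C4–C5 epoxide, C6 TBS ether, C7 2-(PMB-oxy)ethyl chain | O=C1C[C@H](C)C/C=C/[C@@]2(C)O[C@H]2[C@H](O[Si](C)(C)C(C)(C)C)[C@H]1CCOCc3ccc(OC)cc3
A6 | alternative 3 | trans-1-[(E)-propenyl]-2-vinylcyclohexanol carrying the epoxide, C6 TBS ether and C7 side chain (precursor of A5) | C/C=C/[C@]1(O)[C@@H](C=C)[C@@]2(C)O[C@H]2[C@H](O[Si](C)(C)C(C)(C)C)[C@H]1CCOCc3ccc(OC)cc3
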